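**Strategy.** Both lactones (rings C and C') are traced back to (R)-malic acid: the carbinol carbon C8 is malate C2, C8' is malate C3, and C8' carries the benzylic carbon C7' that leads into the 5,5'-linked guaiacyl rings B and B'. Cutting the two C7'–C8' bonds gives two malate units and one biaryl bis(benzylic bromide), made from vanillin by oxidative dimerisation, O-benzylation, reduction and bromination. In one operation two chelated malate alkoxide–enolate dianions are alkylated by the dibromide, which forges both C7'–C8' bonds and sets both C8' stereocentres anti to the pool oxygen. Dioxolanone benzylation at C8 with retention, reduction of C9', lactonisation and hydrogenolysis complete the twofold-symmetric dimer.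

Key step: step 5

Remarks on the chemistry
- Lignan numbering is used: C7–C8(OH)–C9(=O) and C7'–C8'–C9'H2–O in each lactone. Rings A/A' are the outer guaiacyl rings on C7, rings B/B' the inner 5,5'-linked ones on C7', rings C/C' the lactones.
- Stereochemical bookkeeping: the target is (8R,8'R) in both halves. C2 of (R)-malate keeps its descriptor when the benzyl group replaces hydrogen with retention (8R). The (3S) centre of the alkylated malate becomes (8'R) once C4 is reduced to C9', because the CIP ranking of its two carbon neighbours is inverted while the geometry is unchanged. The (2R,3S) alkylation product therefore maps onto the target as drawn.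
- Stoichiometry: the route is two-directional. Steps 1, 5, 7 and 9 each build two molecules of one numbered component into the product; that component stands on the Reactants line with its stoichiometry and, for its second molecule, on the line for reagents that add atoms. Step 2 likewise takes up two molecules of benzyl bromide.
- Assumption: the biaryl axis carries only two ortho substituents and rotates freely, so no atropisomers are expected.
- Compound 12 is taken as commercial; LiN(iPr)2 and LiN(SiMe3)2 are used as commercial solutions.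

Step 1
Reactants: 1 vanillin (2 equiv)
Product: 2 dehydrodivanillin (6,6'-dihydroxy-5,5'-dimethoxybiphenyl-3,3'-dicarbaldehyde)
Conditions: 1 (2 equiv), Na2S2O8 (1.1 equiv), FeSO4·7H2O (cat.), H2O, 50 °C
Reagents that add atoms: vanillin (the second molecule of 1), COc1cc(C=O)ccc1O
Why: Oxidative phenol coupling of two molecules of 1, in which sulfate radical anions generated from persulfate by the divalent iron catalyst form the phenoxyl radical, which can join C–C only at the free ortho carbon C5 because the para position carries the formyl group; this persulfate dimerisation of vanillin is a standard preparation and the sparingly soluble dimer should precipitate from the water.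

Step 2
Reactants: 2 dehydrodivanillin
Product: 3 6,6'-bis(benzyloxy)-5,5'-dimethoxybiphenyl-3,3'-dicarbaldehyde
Conditions: BnBr (2.5 equiv), K2CO3 (3 equiv), DMF, 60 °C
Reagents that add atoms: benzyl bromide, BrCc1ccccc1
Why: Twofold Williamson ether synthesis on both phenoxides in a polar aprotic solvent; the aldehydes are inert, and benzyl is chosen so that all four phenols of the target can be unmasked together in the last step.

Step 3
Reactants: 3 bis(benzyl ether) dialdehyde
Product: 4 [6,6'-bis(benzyloxy)-5,5'-dimethoxybiphenyl-3,3'-diyl]dimethanol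
Conditions: NaBH4, THF/MeOH, 0 °C → rt
Reagents that add atoms: none
Why: Borohydride reduction of the two aryl aldehydes to primary benzylic alcohols, with the ethers untouched.

Step 4
Reactants: 4 biaryl diol
Product: 5 2,2'-bis(benzyloxy)-5,5'-bis(bromomethyl)-3,3'-dimethoxybiphenyl
Conditions: PBr3, CH2Cl2, 0 °C
Reagents that add atoms: phosphorus tribromide, BrP(Br)Br
Why: Alcohol-to-bromide conversion through phosphite esters and SN2 displacement by bromide, which is fast for these electron-rich primary benzylic positions at 0 °C and spares the aryl benzyl ethers; the dibromide should be used promptly.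

Step 5
Reactants: 5 biaryl bis(benzylic bromide); 6 dimethyl (R)-malate (2 equiv incorporated)
Product: 8 tetramethyl 3,3'-{[6,6'-bis(benzyloxy)-5,5'-dimethoxybiphenyl-3,3'-diyl]bis(methylene)}bis[(2R,3S)-2-hydroxybutanedioate], via dilithium malate dianion 7 (not isolated)
Conditions: 6 (5 equiv), LiN(iPr)2 (9.8 equiv), THF, −78 → −20 °C; then 5 (1 equiv), −78 → −10 °C; AcOH quench
Reagents that add atoms: dimethyl (R)-malate (the second molecule of 6), COC(=O)C[C@@H](O)C(=O)OC
Why: Two equivalents of amide base per malate remove the hydroxyl proton and one C3 proton, giving a lithium alkoxide–enolate held in a rigid chelate, and the enolate carbon of one such dianion displaces bromide from each primary benzylic carbon of 5 by SN2, so that two malate units are attached to one biaryl. The closest known reaction type is the Fráter–Seebach alkylation of β-hydroxy ester dianions, established for malate diesters with benzylic halides and used here at both ends of one bis-electrophile. No ring is closed. Each new stereocentre (malate C3, the later C8') is controlled by the neighbouring C2 stereocentre of the chiral pool: the electrophile approaches the enolate face turned away from the C2 ester substituent of the chelate, which places the benzyl group anti to the C2 oxygen and gives (2R,3S). The step needs C- over O-alkylation, anti over syn attack and full conversion at both termini; the aggregated lithium alkoxide is a poor nucleophile at low temperature, the chelate supplies the facial bias, and running 5 as the limiting reagent against excess dianion drives the mono-alkylated intermediate on. Since 5 has no acidic hydrogen, no β-hydrogen and two benzylic sites on separate rings, neither proton transfer nor elimination competes and the two alkylations are independent.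

Step 6
Reactants: 8 bis-malate tetraester
Product: 9 3,3'-{[6,6'-bis(benzyloxy)-5,5'-dimethoxybiphenyl-3,3'-diyl]bis(methylene)}bis[(2R,3S)-2-hydroxybutanedioic acid]
Conditions: LiOH·H2O, THF/MeOH/H2O, 0 °C → rt; then 1 M HCl
Reagents that add atoms: lithium hydroxide, [Li+].[OH-]
Why: Acyl–oxygen saponification of the four methyl esters; below room temperature C8' should not epimerise because its enolisation is disfavoured once the carboxylates have formed, and the aryl benzyl ethers are stable to base.

Step 7
Reactants: 9 bis-malic tetraacid; 10 pivalaldehyde (2 equiv incorporated)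
Product: 11 (2S,2'S)-3,3'-[6,6'-bis(benzyloxy)-5,5'-dimethoxybiphenyl-3,3'-diyl]bis{2-[(2R,4R)-2-tert-butyl-5-oxo-1,3-dioxolan-4-yl]propanoic acid}
Conditions: 10 (6 equiv), TsOH·H2O (cat.), H2SO4 (cat.), CH2Cl2, reflux, 4 Å MS in a Soxhlet
Reagents that add atoms: pivalaldehyde (the second molecule of 10), CC(C)(C)C=O
Why: Seebach acetalisation of an α-hydroxy acid under equilibrating Brønsted acid catalysis, one molecule of 10 condensing at each end with loss of water: the five-membered 1,3-dioxolan-4-one of the α-hydroxy acid is preferred over the six-membered alternative through the β-carboxyl, and the new acetal centre settles as the favoured cis isomer (tert-butyl and side chain on the same face), C8 and C8' being untouched.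

Step 8
Reactants: 12 4-(benzyloxy)-3-methoxybenzyl alcohol
Product: 13 4-(benzyloxy)-3-methoxybenzyl bromide
Conditions: PBr3, Et2O, 0 °C
Reagents that add atoms: phosphorus tribromide, BrP(Br)Br
Why: The same phosphite-ester/SN2 bromination as in step 4 on a primary benzylic alcohol; the bromide is prepared fresh for step 9.

Step 9
Reactants: 11 bis-dioxolanone diacid; 13 4-(benzyloxy)-3-methoxybenzyl bromide (2 equiv incorporated)
Product: 15 (2S,2'S)-3,3'-[6,6'-bis(benzyloxy)-5,5'-dimethoxybiphenyl-3,3'-diyl]bis(2-{(2R,4R)-4-[4-(benzyloxy)-3-methoxybenzyl]-2-tert-butyl-5-oxo-1,3-dioxolan-4-yl}propanoic acid), via tetralithium carboxylate enolate 14 (not isolated)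
Conditions: 13 (3 equiv), LiN(SiMe3)2 (4.6 equiv), THF, −78 → −20 °C (base to 11 first, then 13); then 1 M HCl
Reagents that add atoms: 4-(benzyloxy)-3-methoxybenzyl bromide (the second molecule of 13), COc1cc(CBr)ccc1OCc1ccccc1
Why: Seebach self-regeneration of stereocentres, as known for the dioxolanone of malic acid with its free carboxyl group: after carboxylate formation the second equivalent of base per half enolises the dioxolanone, C8 becomes trigonal while the acetal centre stores the chirality, and one molecule of 13 is attacked at each end on the face trans to the tert-butyl group, so that the new C7–C8 bond takes the place of the former hydrogen (net retention, 8R).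

Step 10
Reactants: 15 bis-benzylated bis-dioxolanone diacid
Product: 17 tetra-O-benzyl bis-5,5-nortrachelogenin, via bis(hydroxymethyl) bis-dioxolanone 16 (not isolated)
Conditions: BH3·SMe2, THF, 0 °C → rt; MeOH quench; then CF3CO2H (cat.), CH2Cl2, rt
Reagents that add atoms: none
Why: Borane reduces the free carboxylic acids through acyloxyboranes much faster than the dioxolanone carbonyl, and under acid the new primary C9' hydroxyl attacks that carbonyl (5-exo-trig transacylation) to give the γ-lactone, releasing pivalaldehyde and the tertiary C8 hydroxyl without touching a stereocentre.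

Step 11
Reactants: 17 tetra-O-benzyl bis-5,5-nortrachelogenin
Product: 18 bis-5,5-nortrachelogenin
Conditions: H2 (1 atm), Pd/C (10 wt%), EtOAc/MeOH, rt
Reagents that add atoms: none
Why: Hydrogenolysis of the four aryl benzyl ethers over palladium on carbon; the lactones and the non-benzylic tertiary alcohols are stable under these neutral conditions.

Compound list
1 | vanillin (4-hydroxy-3-methoxybenzaldehyde) | COc1cc(C=O)ccc1O | starting material
2 | dehydrodivanillin (6,6'-dihydroxy-5,5'-dimethoxybiphenyl-3,3'-dicarbaldehyde) | COc1cc(C=O)cc(-c2cc(C=O)cc(OC)c2O)c1O | intermediate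
3 | 6,6'-bis(benzyloxy)-5,5'-dimethoxybiphenyl-3,3'-dicarbaldehyde | COc1cc(C=O)cc(-c2cc(C=O)cc(OC)c2OCc2ccccc2)c1OCc1ccccc1 | intermediate
4 | [6,6'-bis(benzyloxy)-5,5'-dimethoxybiphenyl-3,3'-diyl]dimethanol | COc1cc(CO)cc(-c2cc(CO)cc(OC)c2OCc2ccccc2)c1OCc1ccccc1 | intermediate
5 | 2,2'-bis(benzyloxy)-5,5'-bis(bromomethyl)-3,3'-dimethoxybiphenyl | BrCc1cc(OC)c(OCc2ccccc2)c(-c2cc(CBr)cc(OC)c2OCc2ccccc2)c1 | intermediate
6 | dimethyl (R)-malate [dimethyl (2R)-2-hydroxybutanedioate] | COC(=O)C[C@@H](O)C(=O)OC | starting material
7 | dilithium alkoxide–enolate of dimethyl (R)-malate (enolate geometry not specified) | [Li+].[Li+].COC([O-])=C[C@@H]([O-])C(=O)OC | intermediate (not isolated)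
8 | tetramethyl 3,3'-{[6,6'-bis(benzyloxy)-5,5'-dimethoxybiphenyl-3,3'-diyl]bis(methylene)}bis[(2R,3S)-2-hydroxybutanedioate] | COC(=O)[C@H](O)[C@H](Cc1cc(OC)c(OCc2ccccc2)c(-c2cc(C[C@H](C(=O)OC)[C@@H](O)C(=O)OC)cc(OC)c2OCc2ccccc2)c1)C(=O)OC | intermediate
9 | 3,3'-{[6,6'-bis(benzyloxy)-5,5'-dimethoxybiphenyl-3,3'-diyl]bis(methylene)}bis[(2R,3S)-2-hydroxybutanedioic acid] | OC(=O)[C@H](O)[C@H](Cc1cc(OC)c(OCc2ccccc2)c(-c2cc(C[C@H](C(=O)O)[C@@H](O)C(=O)O)cc(OC)c2OCc2ccccc2)c1)C(=O)O | intermediate
10 | pivalaldehyde (2,2-dimethylpropanal) | CC(C)(C)C=O | starting material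
11 | (2S,2'S)-3,3'-[6,6'-bis(benzyloxy)-5,5'-dimethoxybiphenyl-3,3'-diyl]bis{2-[(2R,4R)-2-tert-butyl-5-oxo-1,3-dioxolan-4-yl]propanoic acid} (cis-dioxolanones, free C9' acids) | OC(=O)[C@@H](Cc1cc(OC)c(OCc2ccccc2)c(-c2cc(C[C@H](C(=O)O)[C@H]3O[C@@H](C(C)(C)C)OC3=O)cc(OC)c2OCc2ccccc2)c1)[C@H]1O[C@@H](C(C)(C)C)OC1=O | intermediate
12 | 4-(benzyloxy)-3-methoxybenzyl alcohol | COc1cc(CO)ccc1OCc1ccccc1 | starting material
13 | 4-(benzyloxy)-3-methoxybenzyl bromide | COc1cc(CBr)ccc1OCc1ccccc1 | intermediate
14 | tetralithium bis(carboxylate/dioxolanone enolate) derived from 11 | [Li+].[Li+].[Li+].[Li+].[O-]C(=O)[C@@H](Cc1cc(OC)c(OCc2ccccc2)c(-c2cc(C[C@H](C([O-])=O)C3=C([O-])O[C@H](C(C)(C)C)O3)cc(OC)c2OCc2ccccc2)c1)C1=C([O-])O[C@H](C(C)(C)C)O1 | intermediate (not isolated)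
15 | (2S,2'S)-3,3'-[6,6'-bis(benzyloxy)-5,5'-dimethoxybiphenyl-3,3'-diyl]bis(2-{(2R,4R)-4-[4-(benzyloxy)-3-methoxybenzyl]-2-tert-butyl-5-oxo-1,3-dioxolan-4-yl}propanoic acid) | OC(=O)[C@@H](Cc1cc(OC)c(OCc2ccccc2)c(-c2cc(C[C@H](C(=O)O)[C@@]3(Cc4ccc(OCc5ccccc5)c(OC)c4)O[C@@H](C(C)(C)C)OC3=O)cc(OC)c2OCc2ccccc2)c1)[C@@]1(Cc2ccc(OCc3ccccc3)c(OC)c2)O[C@@H](C(C)(C)C)OC1=O | intermediate
16 | diol from 15 in which both CO2H groups are reduced to CH2OH (C9'), all stereocentres unchanged in space | OC[C@@H](Cc1cc(OC)c(OCc2ccccc2)c(-c2cc(C[C@H](CO)[C@@]3(Cc4ccc(OCc5ccccc5)c(OC)c4)O[C@@H](C(C)(C)C)OC3=O)cc(OC)c2OCc2ccccc2)c1)[C@@]1(Cc2ccc(OCc3ccccc3)c(OC)c2)O[C@@H](C(C)(C)C)OC1=O | intermediate (not isolated)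
17 | tetra-O-benzyl bis-5,5-nortrachelogenin: 4,4'-{[6,6'-bis(benzyloxy)-5,5'-dimethoxybiphenyl-3,3'-diyl]bis(methylene)}bis{(3R,4R)-3-[4-(benzyloxy)-3-methoxybenzyl]-3-hydroxyoxolan-2-one} | COc1cc(C[C@]2(O)C(=O)OC[C@H]2Cc2cc(OC)c(OCc3ccccc3)c(-c3cc(C[C@@H]4COC(=O)[C@@]4(O)Cc4ccc(OCc5ccccc5)c(OC)c4)cc(OC)c3OCc3ccccc3)c2)ccc1OCc1ccccc1 | intermediate
18 | bis-5,5-nortrachelogenin: 4,4'-[(6,6'-dihydroxy-5,5'-dimethoxybiphenyl-3,3'-diyl)bis(methylene)]bis[(3R,4R)-3-hydroxy-3-(4-hydroxy-3-methoxybenzyl)oxolan-2-one] | COc1cc(C[C@]2(O)C(=O)OC[C@H]2Cc2cc(OC)c(O)c(-c3cc(C[C@@H]4COC(=O)[C@@]4(O)Cc4ccc(O)c(OC)c4)cc(OC)c3O)c2)ccc1O | target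

Total step count: 11.
Longest linear sequence: 10 steps (1 → 18 through steps 1–7 and 9–11); step 8 is a one-step side branch.

Steps most likely to fail

Step 5. The facial bias of the chelated dianion may be incomplete at one of the two termini, so that mixed anti/syn diastereomers build up statistically and are hard to separate from the twofold-symmetric product; the reaction may also stall after the first alkylation. The fallback sets out from 1 and 6 and returns at 8, and makes the biaryl bond after the alkylation instead of before it. Bromination of 1 (Br2, AcOH, rt) would give 5-bromovanillin F1, which would be O-benzylated (BnBr, K2CO3, DMF) to 4-(benzyloxy)-3-bromo-5-methoxybenzaldehyde F2, reduced with NaBH4 to [4-(benzyloxy)-3-bromo-5-methoxyphenyl]methanol F3 and brominated with PBr3 to 2-(benzyloxy)-1-bromo-5-(bromomethyl)-3-methoxybenzene F4. The dianion of 6 would be alkylated with F4 under the conditions of step 5 to give dimethyl (2R,3S)-3-{[4-(benzyloxy)-3-bromo-5-methoxyphenyl]methyl}-2-hydroxybutanedioate F5, which has a single new stereocentre and should be freed from its syn isomer at this stage. Half of F5 would be converted by Miyaura borylation (B2pin2, Pd(dppf)Cl2, KOAc, dioxane, 80 °C) into dimethyl (2R,3S)-3-{[4-(benzyloxy)-3-methoxy-5-(4,4,5,5-tetramethyl-1,3,2-dioxaborolan-2-yl)phenyl]methyl}-2-hydroxybutanedioate F6. Suzuki–Miyaura coupling of F5 with F6 (Pd(OAc)2, SPhos, K3PO4, toluene/H2O, 60 °C) would then give 8.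

Step 9. The crowded tetra-anion may alkylate slowly at the two fully substituted enolate carbons, the dioxolanone enolate may fragment on warming, and the C8' substituent may work against the acetal centre so that the preference for attack trans to the tert-butyl group erodes. The fallback sets out from 11 and returns at 17; it forms the lactones first and lets the ring substituent at C8' direct the benzylation. Reduction of 11 with BH3·SMe2 would give the bis(hydroxymethyl) bis-dioxolanone F7, which acid (CF3CO2H, CH2Cl2) would convert without isolation into the bis(α-hydroxy lactone) 4,4'-{[6,6'-bis(benzyloxy)-5,5'-dimethoxybiphenyl-3,3'-diyl]bis(methylene)}bis[(3R,4R)-3-hydroxyoxolan-2-one] F8. Double deprotonation of each hydroxy lactone (LiN(iPr)2, 2.2 equiv per lactone, THF/DMPU, −78 °C) and alkylation of the alkoxide–enolate with 13 (one molecule per lactone) is enolate-dianion alkylation of the Fráter–Seebach kind. It should proceed anti to the C8' benzyl group, which places the C7 benzyl trans to C7' and leaves the hydroxyl cis to it, as in 17.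

Step 7. Equilibration may leave trans acetal isomers or six-membered dioxanones, and the poorly soluble tetraacid may react at one end only. The fallback sets out from 9 and returns at 11; it replaces thermodynamic Brønsted-acid acetalisation of the free acid by kinetically controlled silyl-transfer acetalisation. Persilylation of 9 (Me3SiCl, Et3N, CH2Cl2) would give the soluble hexakis(trimethylsilyl) derivative F9, with two silyl esters and one silyl ether per half. Treatment with pivalaldehyde 10 and catalytic Me3SiOTf in CH2Cl2 at −25 °C (Noyori-type acetalisation of α-silyloxy silyl esters) should close the cis dioxolanones under kinetic control, and aqueous work-up would cleave the remaining silyl esters to give 11.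

Further compounds
F1 | step 5 | 5-bromovanillin (3-bromo-4-hydroxy-5-methoxybenzaldehyde) | COc1cc(C=O)cc(Br)c1O
F2 | step 5 | 4-(benzyloxy)-3-bromo-5-methoxybenzaldehyde | COc1cc(C=O)cc(Br)c1OCc1ccccc1
F3 | step 5 | [4-(benzyloxy)-3-bromo-5-methoxyphenyl]methanol | COc1cc(CO)cc(Br)c1OCc1ccccc1
F4 | step 5 | 2-(benzyloxy)-1-bromo-5-(bromomethyl)-3-methoxybenzene | COc1cc(CBr)cc(Br)c1OCc1ccccc1
F5 | step 5 | dimethyl (2R,3S)-3-{[4-(benzyloxy)-3-bromo-5-methoxyphenyl]methyl}-2-hydroxybutanedioate | COC(=O)[C@H](O)[C@H](Cc1cc(Br)c(OCc2ccccc2)c(OC)c1)C(=O)OC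
F6 | step 5 | dimethyl (2R,3S)-3-{[4-(benzyloxy)-3-methoxy-5-(4,4,5,5-tetramethyl-1,3,2-dioxaborolan-2-yl)phenyl]methyl}-2-hydroxybutanedioate | COC(=O)[C@H](O)[C@H](Cc1cc(B2OC(C)(C)C(C)(C)O2)c(OCc2ccccc2)c(OC)c1)C(=O)OC
F7 | step 9 | bis(hydroxymethyl) bis-dioxolanone: diol from 11 with both CO2H groups reduced to CH2OH, (2R,4R)-dioxolanones retained | OC[C@@H](Cc1cc(OC)c(OCc2ccccc2)c(-c2cc(C[C@H](CO)[C@H]3O[C@@H](C(C)(C)C)OC3=O)cc(OC)c2OCc2ccccc2)c1)[C@H]1O[C@@H](C(C)(C)C)OC1=O
F8 | step 9 | 4,4'-{[6,6'-bis(benzyloxy)-5,5'-dimethoxybiphenyl-3,3'-diyl]bis(methylene)}bis[(3R,4R)-3-hydroxyoxolan-2-one] | O[C@H]1C(=O)OC[C@H]1Cc1cc(OC)c(OCc2ccccc2)c(-c2cc(C[C@@H]3COC(=O)[C@@H]3O)cc(OC)c2OCc2ccccc2)c1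
F9 | step 7 | hexakis(trimethylsilyl) derivative of 9 (four trimethylsilyl esters, two trimethylsilyl ethers; 2R,3S in each half) | C[Si](C)(C)OC(=O)[C@H](O[Si](C)(C)C)[C@H](Cc1cc(OC)c(OCc2ccccc2)c(-c2cc(C[C@H](C(=O)O[Si](C)(C)C)[C@@H](O[Si](C)(C)C)C(=O)O[Si](C)(C)C)cc(OC)c2OCc2ccccc2)c1)C(=O)O[Si](C)(C)C
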